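**Plan**

1. Numbering: the target is a 7-oxabicyclo[4.1.0]hept-3-ene with C1 (oxirane carbon carrying the butenoic acid chain), C2 (CHOH), C3 (heptenyl), C4 (CH2OH), C5 (CHOH) and C6 (oxirane CH). These locants are used in all Why lines; in the benzofuran names of the tricyclic intermediates C3a = C1, C7a = C2, C7 = C3, C6 = C4, C5 = C5, C4 = C6.
2. Cuts (retrosynthesis): the side-chain C=C (Wittig on a lactol); C5–OH and CH2OH back to ketone and methyl ester; C3=C4 back to the saturated β-keto ester; then C2–C3 and C1–C6 together. This leaves a four-carbon unit (Knoevenagel adduct of methyl 4-chloroacetoacetate and (E)-oct-2-enal) and a two-carbon unit (5-methoxydihydrofuran-3(2H)-one).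
3. Enabling feature: as a ketone, C5 is 1,5-related to C1 through C4–C3–C2 and 1,3-related to C1 through C6. The cyclohexene ring is therefore a Michael/aldol retron in which the oxirane oxygen is the former carbonyl oxygen of C1 and C6 needs only a leaving group (Darzens closure). The C2 hydroxyl and the CH2 of the C1 side chain lie on the same ring face, so both can be held in a temporary five-membered lactol-acetal ring that fixes the oxirane face.
4. Forward order: the temporary tetrahydrofuran ring is made first (step 3); the carbocycle and then the oxirane arise in one operation (step 4); then follow the ring alkene, the reduction, the opening of the temporary ring with chain extension, and ester hydrolysis.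
5. Stereochemistry: C2 comes from the chiral amine catalyst in step 4; C1 and C6 are relayed from C2 by the cis fusion of the temporary ring and SN2 oxirane closure; C5 comes from hydride attack anti to the oxirane; the two (E)-alkenes come from (E)-oct-2-enal and a stabilised ylide.

Key step: step 4

Assumption: the (R)-catalyst is taken to give (R) at C2 by analogy with the hydrogen-bond-directed enamine model of this catalyst class (its enantiomer is used if the sense proves opposite), and the racemic acetal carbon of the furanone donor is carried as a mixture until step 8 removes it.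

**Route**

Step 1
Reactants: 1 methyl 4-chloro-3-oxobutanoate; 2 (2E)-oct-2-enal
Product: 3 methyl (4E)-2-(chloroacetyl)deca-2,4-dienoate as a 2E/2Z mixture
Conditions: piperidine (10 mol %), AcOH (10 mol %), 4 Å MS, CH2Cl2, 0 °C → rt
Reagents that add atoms: none
Why: Knoevenagel condensation of the active methylene of the β-keto ester with the aldehyde should give the alkylidene β-keto ester with the (E)-alkene of 2 untouched; the geometry of the new C=C is immaterial because both of its carbons (future C3 and C4) are rehybridised in step 4, and any 2H-pyran valence isomer reverts to 3 as 3 is consumed.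

Step 2
Reactants: 4 4,4-dimethoxybutan-2-one
Product: 6 [(4,4-dimethoxybut-1-en-2-yl)oxy]trimethylsilane, via lithium enolate 5 (not isolated)
Conditions: LiN(i-Pr)2 (LDA, 1.1 equiv), THF, −78 °C; then Me3SiCl, −78 → 0 °C
Reagents that add atoms: chlorotrimethylsilane, C[Si](C)(C)Cl
Why: kinetic deprotonation by the hindered amide at the methyl group (the less hindered α-position) and O-silylation of the enolate should give the terminal silyl enol ether (kinetic enolate trapping).

Step 3
Reactants: 6 [(4,4-dimethoxybut-1-en-2-yl)oxy]trimethylsilane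
Product: 8 racemic 5-methoxydihydrofuran-3(2H)-one, via silyloxy ketone 7 (not isolated)
Conditions: mCPBA, hexane, −15 → 0 °C, filter; then Me3SiOTf (2 mol %), CH2Cl2, −78 → −30 °C, pyridine quench
Reagents that add atoms: 3-chloroperoxybenzoic acid, OOC(=O)c1cccc(Cl)c1
Why: Rubottom oxidation (epoxidation of the silyl enol ether and 1,4-silyl shift) installs the future C2 oxygen as a silyl ether, and silyl triflate-catalysed transacetalisation closes the five-membered mixed acetal (5-exo attack of the silyl ether oxygen on the oxocarbenium ion) with loss of methoxytrimethylsilane; the acetal carbon is formed racemic and is removed in step 8.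

Step 4
Reactants: 3 methyl (4E)-2-(chloroacetyl)deca-2,4-dienoate; 8 racemic 5-methoxydihydrofuran-3(2H)-one (1.5 equiv)
Product: 11 methyl (3aS,4S,7aR)-3a,4-epoxy-7-[(E)-hept-1-en-1-yl]-2-methoxy-5-oxooctahydro-1-benzofuran-6-carboxylate (epimers at the acetal carbon and at C6 and C7 of this name), via Michael adduct 9 (not isolated), via chlorohydrin 10 (not isolated)
Conditions: (R)-5-(pyrrolidin-2-yl)-1H-tetrazole (20 mol %), CH2Cl2, 0 °C → rt; then K2CO3 (2 equiv), DMF, 0 °C → rt
Reagents that add atoms: none
Why: Proposed new method: the enamine formed from the catalyst and 8 at its oxygen-bearing CH2 (the more acidic α-position) adds 1,4 to the doubly activated alkylidene β-keto ester 3 to make C2–C3, and once base is added the chlorine-bearing carbon of the chloromethyl ketone adds as its enolate to the furanone carbonyl to make C1–C6, after which the tertiary alkoxide displaces chloride. The closest known reaction types are the Robinson annulation (Michael addition then intramolecular aldol addition), the Darzens condensation, and the amine-catalysed Michael/aldol/chloride-displacement sequence of 4-chloroacetoacetates with enals that gives 2,3-epoxycyclohexanones; new here is that a ketone supplies the two-carbon unit as Michael donor and then serves as the aldol acceptor. The carbocycle closes by a 6-(enolendo)-exo-trig aldol addition and the oxirane by a 3-exo-tet displacement. C2 is set by the catalyst (attack on the hydrogen-bond-directed face of the enamine); C1 follows from C2 because the chain on C2 can reach the furanone carbonyl only from its own face, which gives a cis ring fusion and puts the oxirane oxygen trans to the C2 oxygen; C6 is fixed by SN2 inversion in the oxirane closure, the epimerisable chlorohydrin carbon funnelling through the anti arrangement; C3, C4 and the acetal carbon remain mixtures and are erased later. The step needs 1,4- over 1,6-addition (secured by the two carbonyl groups on C4, which polarise C3 most) and aldol addition from C6 instead of from the other furanone CH2 onto C5 (secured because C5 sits in an enolised β-keto ester and that mode would give a bridged ring), and the irreversible oxirane closure pulls the reversible ketone aldol addition forward.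

Step 5
Reactants: 11 methyl (3aS,4S,7aR)-3a,4-epoxy-7-[(E)-hept-1-en-1-yl]-2-methoxy-5-oxooctahydro-1-benzofuran-6-carboxylate
Product: 13 methyl (3aS,4S,7aR)-3a,4-epoxy-7-[(E)-hept-1-en-1-yl]-2-methoxy-5-oxo-2,3,3a,4,5,7a-hexahydro-1-benzofuran-6-carboxylate, via selenide 12 (not isolated)
Conditions: PhSeCl (1.1 equiv), pyridine (1.2 equiv), CH2Cl2, 0 °C; then H2O2 (30 % aq.), 0 °C → rt
Reagents that add atoms: none
Why: selenenylation of the β-keto ester at its only enolisable carbon (C4) from the face opposite the C3 substituent, then oxidation and syn-elimination of the selenoxide with the C3 hydrogen (selenoxide elimination), should give the C3=C4 alkene conjugated with ketone, ester and heptenyl group, which erases the stereocentres at C3 and C4.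

Step 6
Reactants: 13 methyl (3aS,4S,7aR)-3a,4-epoxy-7-[(E)-hept-1-en-1-yl]-2-methoxy-5-oxo-2,3,3a,4,5,7a-hexahydro-1-benzofuran-6-carboxylate
Product: 14 (3aS,4R,5R,7aR)-3a,4-epoxy-7-[(E)-hept-1-en-1-yl]-6-(hydroxymethyl)-2-methoxy-2,3,3a,4,5,7a-hexahydro-1-benzofuran-5-ol
Conditions: i-Bu2AlH (DIBAL-H, 5 equiv), CH2Cl2, −78 °C; aq. potassium sodium tartrate
Reagents that add atoms: none
Why: i-Bu2AlH should reduce the enone carbonyl in 1,2-fashion and the conjugated methyl ester to the primary allylic alcohol, hydride approaching C5 anti to the adjacent oxirane oxygen so that the C5 hydroxyl ends cis to the oxirane as in the target (substrate-controlled carbonyl reduction); acetal and oxirane survive at −78 °C.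

Step 7
Reactants: 14 (3aS,4R,5R,7aR)-3a,4-epoxy-7-[(E)-hept-1-en-1-yl]-6-(hydroxymethyl)-2-methoxy-2,3,3a,4,5,7a-hexahydro-1-benzofuran-5-ol
Product: 15 (3aS,4R,5R,7aR)-3a,4-epoxy-7-[(E)-hept-1-en-1-yl]-6-(hydroxymethyl)-2,3,3a,4,5,7a-hexahydro-1-benzofuran-2,5-diol (anomer mixture)
Conditions: PPTS (20 mol %), acetone/H2O (4:1), rt
Reagents that add atoms: water, O
Why: the mixed acetal is of the 2-deoxyfuranoside type (no oxygen on the neighbouring CH2) and should hydrolyse under buffered weak acid that leaves the oxirane and the dienylic alcohol alone (acetal hydrolysis to the lactol).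

Step 8
Reactants: 15 (3aS,4R,5R,7aR)-3a,4-epoxy-7-[(E)-hept-1-en-1-yl]-6-(hydroxymethyl)-2,3,3a,4,5,7a-hexahydro-1-benzofuran-2,5-diol; 16 ethyl 2-(triphenylphosphoranylidene)propanoate
Product: 17 ethyl (2E)-4-[(1S,2R,5R,6R)-3-[(1E)-hept-1-en-1-yl]-2,5-dihydroxy-4-(hydroxymethyl)-7-oxabicyclo[4.1.0]hept-3-en-1-yl]-2-methylbut-2-enoate
Conditions: PhCO2H (10 mol %), toluene, 60 °C
Reagents that add atoms: none
Why: Wittig olefination of the lactol through its open hydroxy aldehyde with the α-methyl stabilised ylide should give the (E)-trisubstituted enoate (thermodynamic control of stabilised ylides) and free the C2 hydroxyl in the same event, which removes the temporary ring and its acetal stereocentre.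

Step 9
Reactants: 17 ethyl (2E)-4-[(1S,2R,5R,6R)-3-[(1E)-hept-1-en-1-yl]-2,5-dihydroxy-4-(hydroxymethyl)-7-oxabicyclo[4.1.0]hept-3-en-1-yl]-2-methylbut-2-enoate
Product: 18 (2E)-4-[(1S,2R,5R,6R)-3-[(1E)-hept-1-en-1-yl]-2,5-dihydroxy-4-(hydroxymethyl)-7-oxabicyclo[4.1.0]hept-3-en-1-yl]-2-methylbut-2-enoic acid (target)
Conditions: LiOH·H2O (3 equiv), THF/MeOH/H2O (3:1:1), 0 °C → rt; then 0.5 M HCl to pH 4 at 0 °C
Reagents that add atoms: lithium hydroxide, [Li+].[OH-]
Why: saponification of the ethyl ester and careful acidification should give the acid; the C5 alkoxide is cis to the oxirane and the C2 alkoxide faces the fully substituted C1, so neither can open the oxirane by backside attack (ester hydrolysis).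

**Compound list**

1 | methyl 4-chloro-3-oxobutanoate | COC(=O)CC(=O)CCl | starting material
2 | (2E)-oct-2-enal | CCCCC/C=C/C=O | starting material
3 | methyl (4E)-2-(chloroacetyl)deca-2,4-dienoate (2E/2Z mixture) | CCCCC/C=C/C=C(C(=O)OC)C(=O)CCl | intermediate
4 | 4,4-dimethoxybutan-2-one | CC(=O)CC(OC)OC | starting material
5 | lithium 4,4-dimethoxybut-1-en-2-olate | [Li]OC(=C)CC(OC)OC | intermediate
6 | [(4,4-dimethoxybut-1-en-2-yl)oxy]trimethylsilane | C=C(CC(OC)OC)O[Si](C)(C)C | intermediate
7 | 4,4-dimethoxy-1-[(trimethylsilyl)oxy]butan-2-one | C[Si](C)(C)OCC(=O)CC(OC)OC | intermediate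
8 | 5-methoxydihydrofuran-3(2H)-one (racemic) | COC1CC(=O)CO1 | intermediate
9 | methyl (4E)-2-(chloroacetyl)-3-[(2R)-5-methoxy-3-oxooxolan-2-yl]dec-4-enoate (mixture at C2, C3 and the acetal carbon) | CCCCC/C=C/C(C(C(=O)OC)C(=O)CCl)[C@H]1OC(OC)CC1=O | intermediate
10 | methyl (3aS,4R,7aR)-4-chloro-7-[(E)-hept-1-en-1-yl]-3a-hydroxy-2-methoxy-5-oxooctahydro-1-benzofuran-6-carboxylate (mixture at C2, C6, C7) | CCCCC/C=C/C1C(C(=O)OC)C(=O)[C@H](Cl)[C@]2(O)CC(OC)O[C@H]12 | intermediate
11 | methyl (3aS,4S,7aR)-3a,4-epoxy-7-[(E)-hept-1-en-1-yl]-2-methoxy-5-oxooctahydro-1-benzofuran-6-carboxylate (mixture at C2, C6, C7) | CCCCC/C=C/C1C(C(=O)OC)C(=O)[C@H]2O[C@@]2(CC(OC)O3)[C@@H]13 | intermediate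
12 | methyl (3aS,4S,7aR)-3a,4-epoxy-7-[(E)-hept-1-en-1-yl]-2-methoxy-5-oxo-6-(phenylselanyl)octahydro-1-benzofuran-6-carboxylate (mixture at C2, C6, C7) | CCCCC/C=C/C1C(C(=O)OC)([Se]c4ccccc4)C(=O)[C@H]2O[C@@]2(CC(OC)O3)[C@@H]13 | intermediate
13 | methyl (3aS,4S,7aR)-3a,4-epoxy-7-[(E)-hept-1-en-1-yl]-2-methoxy-5-oxo-2,3,3a,4,5,7a-hexahydro-1-benzofuran-6-carboxylate (mixture at C2) | CCCCC/C=C/C1=C(C(=O)OC)C(=O)[C@H]2O[C@@]2(CC(OC)O3)[C@@H]13 | intermediate
14 | (3aS,4R,5R,7aR)-3a,4-epoxy-7-[(E)-hept-1-en-1-yl]-6-(hydroxymethyl)-2-methoxy-2,3,3a,4,5,7a-hexahydro-1-benzofuran-5-ol (mixture at C2) | CCCCC/C=C/C1=C(CO)[C@@H](O)[C@H]2O[C@@]2(CC(OC)O3)[C@@H]13 | intermediate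
15 | (3aS,4R,5R,7aR)-3a,4-epoxy-7-[(E)-hept-1-en-1-yl]-6-(hydroxymethyl)-2,3,3a,4,5,7a-hexahydro-1-benzofuran-2,5-diol (anomer mixture) | CCCCC/C=C/C1=C(CO)[C@@H](O)[C@H]2O[C@@]2(CC(O)O3)[C@@H]13 | intermediate
16 | ethyl 2-(triphenylphosphoranylidene)propanoate | CCOC(=O)C(C)=P(c1ccccc1)(c1ccccc1)c1ccccc1 | starting material
17 | ethyl (2E)-4-[(1S,2R,5R,6R)-3-[(1E)-hept-1-en-1-yl]-2,5-dihydroxy-4-(hydroxymethyl)-7-oxabicyclo[4.1.0]hept-3-en-1-yl]-2-methylbut-2-enoate | CCCCC/C=C/C1=C(CO)[C@@H](O)[C@H]2O[C@@]2(C/C=C(\C)C(=O)OCC)[C@@H]1O | intermediate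
18 | (2E)-4-[(1S,2R,5R,6R)-3-[(1E)-hept-1-en-1-yl]-2,5-dihydroxy-4-(hydroxymethyl)-7-oxabicyclo[4.1.0]hept-3-en-1-yl]-2-methylbut-2-enoic acid | CCCCC/C=C/C1=C(CO)[C@@H](O)[C@H]2O[C@@]2(C/C=C(\C)C(=O)O)[C@@H]1O | target

**Step count and risks**

Total steps: 9. Longest linear sequence: 8 steps (4 → 18, steps 2 to 9).

Steps most likely to fail:

1. Step 4 (Proposed new method). What may go wrong: enamine formation at the furanone CH2 next to the acetal carbon followed by loss of methanol; N-alkylation of the catalyst by the chloromethyl ketone; partial override of catalyst control by the remote acetal stereocentre of the racemic donor; base-induced epimerisation at C2 of the open Michael adduct before the slower ketone aldol addition closes the ring. Fallback, setting out from 8 (with 3) and returning at 11: 8 is silylated with Me3SiOTf and Et3N toward its oxygen-bearing carbon to give the silyl enol ether [(5-methoxy-4,5-dihydrofuran-3-yl)oxy]trimethylsilane F1. A Mukaiyama–Michael addition of F1 to 3, catalysed by Cu(OTf)2 and (S,S)-2,2'-isopropylidenebis(4-tert-butyl-2-oxazoline) (divalent copper chelated by the two carbonyl groups of 3; ligand enantiomer chosen for (R) at C2) with (CF3)2CHOH as silyl acceptor at −78 °C, gives Michael adduct 9, which is isolated this time. K2CO3 in DMF at 0 °C then closes 9 through 10 to 11 by an intramolecular Darzens reaction, so the two bonds are made in two separate operations of known type and no nucleophilic amine is present.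

2. Step 6. What may go wrong: conjugate hydride addition to the doubly activated dienyl enone ester, or hydride delivery syn to the oxirane so that the C5 epimer forms. Fallback, setting out from 13 and returning at 14, written for the case that simple hydrides attack syn to the oxirane: Luche reduction (NaBH4, CeCl3·7H2O, MeOH, −78 °C) secures clean 1,2-reduction of the ketone only and gives methyl (3aS,4R,5S,7aR)-3a,4-epoxy-7-[(E)-hept-1-en-1-yl]-5-hydroxy-2-methoxy-2,3,3a,4,5,7a-hexahydro-1-benzofuran-6-carboxylate F2. Mitsunobu inversion at C5 (4-nitrobenzoic acid, PPh3, diisopropyl azodicarboxylate, THF, 0 °C) gives methyl (3aS,4R,5R,7aR)-3a,4-epoxy-7-[(E)-hept-1-en-1-yl]-2-methoxy-5-[(4-nitrobenzoyl)oxy]-2,3,3a,4,5,7a-hexahydro-1-benzofuran-6-carboxylate F3. i-Bu2AlH at −78 °C then cleaves the benzoate and reduces the methyl ester to give 14.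

3. Step 8. What may go wrong: slow opening and olefination of the lactol by the hindered stabilised ylide at the temperature it needs, during which the freed C2 hydroxyl re-adds to the new enoate (oxa-Michael closure) or the open β,γ-epoxy aldehyde eliminates with opening of the oxirane. Fallback, setting out from 15 and returning at 17: 15 is methylenated quickly at low temperature with Ph3P=CH2 (from Ph3PCH3Br and KN(SiMe3)2, THF, −20 → 0 °C) to give (1S,2R,5R,6R)-3-[(E)-hept-1-en-1-yl]-4-(hydroxymethyl)-1-(prop-2-en-1-yl)-7-oxabicyclo[4.1.0]hept-3-ene-2,5-diol F4. Cross-metathesis of the terminal alkene of F4 with excess ethyl methacrylate (second-generation Hoveyda–Grubbs catalyst, CH2Cl2, 40 °C) then builds the (E)-2-methyl enoate under neutral conditions and gives 17.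

Further compounds
F1 | step 4 | [(5-methoxy-4,5-dihydrofuran-3-yl)oxy]trimethylsilane | COC1CC(O[Si](C)(C)C)=CO1
F2 | step 6 | methyl (3aS,4R,5S,7aR)-3a,4-epoxy-7-[(E)-hept-1-en-1-yl]-5-hydroxy-2-methoxy-2,3,3a,4,5,7a-hexahydro-1-benzofuran-6-carboxylate | CCCCC/C=C/C1=C(C(=O)OC)[C@H](O)[C@H]2O[C@@]2(CC(OC)O3)[C@@H]13
F3 | step 6 | methyl (3aS,4R,5R,7aR)-3a,4-epoxy-7-[(E)-hept-1-en-1-yl]-2-methoxy-5-[(4-nitrobenzoyl)oxy]-2,3,3a,4,5,7a-hexahydro-1-benzofuran-6-carboxylate | CCCCC/C=C/C1=C(C(=O)OC)[C@@H](OC(=O)c4ccc(cc4)[N+](=O)[O-])[C@H]2O[C@@]2(CC(OC)O3)[C@@H]13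
F4 | step 8 | (1S,2R,5R,6R)-3-[(E)-hept-1-en-1-yl]-4-(hydroxymethyl)-1-(prop-2-en-1-yl)-7-oxabicyclo[4.1.0]hept-3-ene-2,5-diol | CCCCC/C=C/C1=C(CO)[C@@H](O)[C@H]2O[C@@]2(CC=C)[C@@H]1O
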